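Each acyl chain (C1' ester carbonyl to C6' methyl) holds at C3' one CH2CHO branch and one C4'(CHO)=C5'H–C6'H3 branch. The second is the first after condensation with acetaldehyde, so removing both C4'=C5' bonds leaves two 3-substituted glutaraldehyde esters with prochiral C3' atoms. A chiral amine should condense one enantiotopic branch of each chain with one molecule of acetaldehyde, creating both enals and both C3' stereocentres in one operation, while the all-trans cyclopentane ring only carries the chains. The substrate is the bis[5-oxo-3-(2-oxoethyl)pentanoate] of the silylene-protected core diol, reached by ozonolysis of a bis(cyclopent-3-enylacetate).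

Key step: step 11

Remark on the chemistry: the sense of branch selection in step 11 cannot be taken from precedent. The route is written for the amine antipode that gives the (3'S) centres (open enamine face anti to the ester-bearing CH2 group of C3'); a single-arm model ester would show which one that is.

**Route**

Step 1
Reactants: 1 (1S,4R)-cis-4-acetoxy-2-cyclopenten-1-ol; 2 dimethyl malonate
Product: 3 dimethyl 2-[(1R,4S)-4-hydroxycyclopent-2-en-1-yl]propanedioate
Conditions: NaH, Pd(PPh3)4 (cat.), THF, 0 °C to 50 °C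
Reagents that add atoms: none
Why: Tsuji–Trost allylic alkylation, in which zerovalent palladium ionises the acetate with inversion and the soft malonate anion attacks the allyl terminus remote from the hydroxyl with a second inversion, so the malonate should replace the acetate with net retention (cis to OH) and fix the ring carbon that becomes C4 of the core.

Step 2
Reactants: 3 dimethyl 2-[(1R,4S)-4-hydroxycyclopent-2-en-1-yl]propanedioate
Product: 4 2-[(1R,4S)-4-hydroxycyclopent-2-en-1-yl]propane-1,3-diol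
Conditions: LiAlH4, THF, 0 °C to rt
Reagents that add atoms: none
Why: hydride reduction of both esters of a monosubstituted malonate to the 1,3-diol, which should leave the isolated alkene and both stereocentres untouched.

Step 3
Reactants: 4 2-[(1R,4S)-4-hydroxycyclopent-2-en-1-yl]propane-1,3-diol
Product: 5 (1S,4R)-4-(2,2-di-tert-butyl-1,3,2-dioxasilinan-5-yl)cyclopent-2-en-1-ol
Conditions: t-Bu2Si(OTf)2 (1.05 equiv), 2,6-lutidine, DMF/CH2Cl2, −20 °C to 0 °C
Reagents that add atoms: di-tert-butylsilyl bis(trifluoromethanesulfonate), CC(C)(C)[Si](OS(=O)(=O)C(F)(F)F)(OS(=O)(=O)C(F)(F)F)C(C)(C)C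
Why: cyclic silylene formation, in which the reagent silylates a primary hydroxyl first and the second primary hydroxyl closes the six-membered dioxasilinane, a ring the secondary allylic hydroxyl cannot form, so that hydroxyl should stay free.

Step 4
Reactants: 5 (1S,4R)-4-(2,2-di-tert-butyl-1,3,2-dioxasilinan-5-yl)cyclopent-2-en-1-ol
Product: 6 (4R)-4-(2,2-di-tert-butyl-1,3,2-dioxasilinan-5-yl)cyclopent-2-en-1-one
Conditions: Dess–Martin periodinane, CH2Cl2, 0 °C to rt
Reagents that add atoms: none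
Why: Dess–Martin oxidation of the allylic alcohol to the enone under nearly neutral conditions, which should preserve the γ-stereocentre and the silylene.

Step 5
Reactants: 6 (4R)-4-(2,2-di-tert-butyl-1,3,2-dioxasilinan-5-yl)cyclopent-2-en-1-one
Product: 8 (2R,3S,4R)-4-(2,2-di-tert-butyl-1,3,2-dioxasilinan-5-yl)-3-ethenyl-2-methylcyclopentan-1-one, via bromomagnesium enolate 7 (not isolated)
Conditions: CH2=CHMgBr, CuBr·SMe2 (cat.), THF, −78 °C; then MeI, HMPA, −78 °C to −20 °C
Reagents that add atoms: vinylmagnesium bromide, C=C[Mg]Br; iodomethane, CI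
Why: copper-catalysed conjugate addition followed by enolate alkylation, in which the vinyl group should add to C3 anti to the bulky C4 substituent and the regiodefined enolate should be methylated at C2 anti to the new vinyl group, giving the 2,3-trans-3,4-trans ketone that is also the more stable arrangement at the epimerisable C2.

Step 6
Reactants: 8 (2R,3S,4R)-4-(2,2-di-tert-butyl-1,3,2-dioxasilinan-5-yl)-3-ethenyl-2-methylcyclopentan-1-one
Product: 9 (1S,2R,3S,4R)-4-(2,2-di-tert-butyl-1,3,2-dioxasilinan-5-yl)-3-ethenyl-2-methylcyclopentan-1-ol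
Conditions: LiBH(s-Bu)3, THF, −78 °C; aqueous work-up
Reagents that add atoms: none
Why: bulky trialkylborohydride reduction, in which hydride should attack the carbonyl face opposite the adjacent C2 methyl group and give the alcohol cis to that methyl (1S), a centre that is inverted on purpose in step 9.

Step 7
Reactants: 9 (1S,2R,3S,4R)-4-(2,2-di-tert-butyl-1,3,2-dioxasilinan-5-yl)-3-ethenyl-2-methylcyclopentan-1-ol
Product: 11 (1S,2R,3S,4R)-4-(2,2-di-tert-butyl-1,3,2-dioxasilinan-5-yl)-3-(hydroxymethyl)-2-methylcyclopentan-1-ol, via secondary ozonide 10 (not isolated)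
Conditions: O3, CH2Cl2, −78 °C; then NaBH4, MeOH, −78 °C to 0 °C
Reagents that add atoms: ozone, [O-][O+]=O
Why: ozonolysis with reductive NaBH4 work-up, which should turn the vinyl group into the hydroxymethyl group without touching a stereocentre.

Step 8
Reactants: 11 (1S,2R,3S,4R)-4-(2,2-di-tert-butyl-1,3,2-dioxasilinan-5-yl)-3-(hydroxymethyl)-2-methylcyclopentan-1-ol; 12 2-(cyclopent-3-en-1-yl)acetic acid
Product: 13 [(1S,2R,3S,5R)-5-(2,2-di-tert-butyl-1,3,2-dioxasilinan-5-yl)-3-hydroxy-2-methylcyclopentyl]methyl 2-(cyclopent-3-en-1-yl)acetate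
Conditions: 12 (1.05 equiv), EDC·HCl, DMAP (cat.), CH2Cl2, 0 °C
Reagents that add atoms: none
Why: Steglich-type carbodiimide esterification, which should acylate the unhindered primary hydroxyl well before the secondary hydroxyl that is flanked by the cis methyl group.

Step 9
Reactants: 13 [(1S,2R,3S,5R)-5-(2,2-di-tert-butyl-1,3,2-dioxasilinan-5-yl)-3-hydroxy-2-methylcyclopentyl]methyl 2-(cyclopent-3-en-1-yl)acetate; 12 2-(cyclopent-3-en-1-yl)acetic acid
Product: 14 (1R,2R,3S,4R)-3-({[2-(cyclopent-3-en-1-yl)acetyl]oxy}methyl)-4-(2,2-di-tert-butyl-1,3,2-dioxasilinan-5-yl)-2-methylcyclopentyl 2-(cyclopent-3-en-1-yl)acetate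
Conditions: 12 (2 equiv), PPh3, DIAD, toluene, 0 °C to rt
Reagents that add atoms: none
Why: Mitsunobu esterification, in which the carboxylate displaces the oxyphosphonium group in an SN2 step, so the carbinol carbon should be inverted to 1R and the ester placed trans to the C2 methyl group as the target requires.

Step 10
Reactants: 14 (1R,2R,3S,4R)-3-({[2-(cyclopent-3-en-1-yl)acetyl]oxy}methyl)-4-(2,2-di-tert-butyl-1,3,2-dioxasilinan-5-yl)-2-methylcyclopentyl 2-(cyclopent-3-en-1-yl)acetate
Product: 16 (1R,2R,3S,4R)-4-(2,2-di-tert-butyl-1,3,2-dioxasilinan-5-yl)-2-methyl-3-({[5-oxo-3-(2-oxoethyl)pentanoyl]oxy}methyl)cyclopentyl 5-oxo-3-(2-oxoethyl)pentanoate, via bis-ozonide 15 (not isolated)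
Conditions: O3, CH2Cl2, −78 °C; then Me2S, −78 °C to rt; used at once
Reagents that add atoms: ozone, [O-][O+]=O
Why: ozonolysis with reductive Me2S work-up, which should cleave both cyclopentenes, the only C=C bonds present, to the two symmetric 1,5-dialdehyde arms.

Step 11
Reactants: 16 (1R,2R,3S,4R)-4-(2,2-di-tert-butyl-1,3,2-dioxasilinan-5-yl)-2-methyl-3-({[5-oxo-3-(2-oxoethyl)pentanoyl]oxy}methyl)cyclopentyl 5-oxo-3-(2-oxoethyl)pentanoate; 17 acetaldehyde (two molecules are consumed, one for each arm)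
Product: 19 (1R,2R,3S,4R)-4-(2,2-di-tert-butyl-1,3,2-dioxasilinan-5-yl)-3-({[(3S,4E)-4-formyl-3-(2-oxoethyl)hex-4-enoyl]oxy}methyl)-2-methylcyclopentyl (3S,4E)-4-formyl-3-(2-oxoethyl)hex-4-enoate, via twofold aldol adduct 18 (not isolated)
Conditions: α,α-diphenylprolinol trimethylsilyl ether (40 mol%, antipode chosen for the 3'S configuration), PhCO2H (40 mol%), 17 (2.2 equiv, slow addition), toluene (0.02 M), 0 °C
Reagents that add atoms: acetaldehyde (the second molecule of 17), CC=O
Why: Proposed new method: the amine should form enamines reversibly at the CH2CHO branches, the enamine of one branch of each arm adds to one molecule of acetaldehyde (two in all, each supplying C5' and C6' of one arm) to give aldol 18, and loss of water through the enamine (E1cB) followed by hydrolysis releases the 2-substituted but-2-enal, whose E form (methyl anti to formyl) is the stable one. The closest known reaction types are the amine/acid-catalysed Mannich-type α-methylenation of aldehydes and the amine-catalysed enamine desymmetrisation of prochiral dialdehydes; their union on a 3-substituted glutaraldehyde with acetaldehyde as acceptor is without example. No ring closes, since the formyl groups of one arm are 1,5-related and an intramolecular aldol would demand a cyclobutane. Each C3' centre is controlled by the C2 stereocentre of the pyrrolidine alone: its CPh2OTMS group leaves one enamine face open, and only in the enamine of one of the two enantiotopic branches does that open face lie anti to the CH2CO2R group of C3', so that branch should condense faster, while the ring stereocentres, at least four bonds away, should have little say. The step also needs cross- over self-condensation and one condensation per arm: slow addition of a slight excess of acetaldehyde keeps the substrate enamines in excess, the condensed branch has lost its α-hydrogens, and the new trisubstituted enal crowds the remaining branch.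

Step 12
Reactants: 19 (1R,2R,3S,4R)-4-(2,2-di-tert-butyl-1,3,2-dioxasilinan-5-yl)-3-({[(3S,4E)-4-formyl-3-(2-oxoethyl)hex-4-enoyl]oxy}methyl)-2-methylcyclopentyl (3S,4E)-4-formyl-3-(2-oxoethyl)hex-4-enoate
Product: 20 (1R,2R,3S,4R)-4-(1,3-dihydroxypropan-2-yl)-3-({[(3S,4E)-4-formyl-3-(2-oxoethyl)hex-4-enoyl]oxy}methyl)-2-methylcyclopentyl (3S,4E)-4-formyl-3-(2-oxoethyl)hex-4-enoate
Conditions: HF·pyridine, pyridine, THF, 0 °C
Reagents that add atoms: none
Why: fluoride-induced cleavage of the two Si–O bonds (silylene deprotection) under buffered conditions that should spare the esters, the enals and the aldehydes and touch no stereocentre.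

**Compound list**

1 | (1S,4R)-cis-4-acetoxy-2-cyclopenten-1-ol | CC(=O)O[C@H]1C=C[C@@H](O)C1 | starting material
2 | dimethyl malonate | COC(=O)CC(=O)OC | starting material
3 | dimethyl 2-[(1R,4S)-4-hydroxycyclopent-2-en-1-yl]propanedioate | COC(=O)C(C(=O)OC)[C@H]1C=C[C@@H](O)C1 | intermediate
4 | 2-[(1R,4S)-4-hydroxycyclopent-2-en-1-yl]propane-1,3-diol | OCC(CO)[C@H]1C=C[C@@H](O)C1 | intermediate
5 | (1S,4R)-4-(2,2-di-tert-butyl-1,3,2-dioxasilinan-5-yl)cyclopent-2-en-1-ol | CC(C)(C)[Si]1(C(C)(C)C)OCC(CO1)[C@H]1C=C[C@@H](O)C1 | intermediate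
6 | (4R)-4-(2,2-di-tert-butyl-1,3,2-dioxasilinan-5-yl)cyclopent-2-en-1-one | CC(C)(C)[Si]1(C(C)(C)C)OCC(CO1)[C@H]1C=CC(=O)C1 | intermediate
7 | bromomagnesium (3S,4R)-4-(2,2-di-tert-butyl-1,3,2-dioxasilinan-5-yl)-3-ethenylcyclopent-1-en-1-olate | C=C[C@@H]1C=C(O[Mg]Br)C[C@H]1C1CO[Si](C(C)(C)C)(C(C)(C)C)OC1 | intermediate (not isolated)
8 | (2R,3S,4R)-4-(2,2-di-tert-butyl-1,3,2-dioxasilinan-5-yl)-3-ethenyl-2-methylcyclopentan-1-one | C=C[C@@H]1[C@@H](C)C(=O)C[C@H]1C1CO[Si](C(C)(C)C)(C(C)(C)C)OC1 | intermediate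
9 | (1S,2R,3S,4R)-4-(2,2-di-tert-butyl-1,3,2-dioxasilinan-5-yl)-3-ethenyl-2-methylcyclopentan-1-ol | C=C[C@@H]1[C@@H](C)[C@@H](O)C[C@H]1C1CO[Si](C(C)(C)C)(C(C)(C)C)OC1 | intermediate
10 | secondary ozonide of 9: the vinyl group as a 1,2,4-trioxolan-3-yl group (trioxolane carbon unassigned) | C1OC(OO1)[C@@H]1[C@@H](C)[C@@H](O)C[C@H]1C1CO[Si](C(C)(C)C)(C(C)(C)C)OC1 | intermediate (not isolated)
11 | (1S,2R,3S,4R)-4-(2,2-di-tert-butyl-1,3,2-dioxasilinan-5-yl)-3-(hydroxymethyl)-2-methylcyclopentan-1-ol | OC[C@@H]1[C@@H](C)[C@@H](O)C[C@H]1C1CO[Si](C(C)(C)C)(C(C)(C)C)OC1 | intermediate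
12 | 2-(cyclopent-3-en-1-yl)acetic acid | OC(=O)CC1CC=CC1 | starting material
13 | [(1S,2R,3S,5R)-5-(2,2-di-tert-butyl-1,3,2-dioxasilinan-5-yl)-3-hydroxy-2-methylcyclopentyl]methyl 2-(cyclopent-3-en-1-yl)acetate | O=C(CC1CC=CC1)OC[C@@H]1[C@@H](C)[C@@H](O)C[C@H]1C1CO[Si](C(C)(C)C)(C(C)(C)C)OC1 | intermediate
14 | (1R,2R,3S,4R)-3-({[2-(cyclopent-3-en-1-yl)acetyl]oxy}methyl)-4-(2,2-di-tert-butyl-1,3,2-dioxasilinan-5-yl)-2-methylcyclopentyl 2-(cyclopent-3-en-1-yl)acetate | O=C(CC1CC=CC1)OC[C@@H]1[C@@H](C)[C@H](OC(=O)CC2CC=CC2)C[C@H]1C1CO[Si](C(C)(C)C)(C(C)(C)C)OC1 | intermediate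
15 | bis-ozonide of 14: each cyclopentene as a 6,7,8-trioxabicyclo[3.2.1]octane | O=C(CC1CC2OOC(C1)O2)OC[C@@H]1[C@@H](C)[C@H](OC(=O)CC2CC3OOC(C2)O3)C[C@H]1C1CO[Si](C(C)(C)C)(C(C)(C)C)OC1 | intermediate (not isolated)
16 | (1R,2R,3S,4R)-4-(2,2-di-tert-butyl-1,3,2-dioxasilinan-5-yl)-2-methyl-3-({[5-oxo-3-(2-oxoethyl)pentanoyl]oxy}methyl)cyclopentyl 5-oxo-3-(2-oxoethyl)pentanoate | O=CCC(CC=O)CC(=O)OC[C@@H]1[C@@H](C)[C@H](OC(=O)CC(CC=O)CC=O)C[C@H]1C1CO[Si](C(C)(C)C)(C(C)(C)C)OC1 | intermediate
17 | acetaldehyde | CC=O | starting material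
18 | twofold aldol adduct: each arm a (3S)-4-formyl-5-hydroxy-3-(2-oxoethyl)hexanoate (C4' and C5' unassigned) | CC(O)C(C=O)[C@@H](CC=O)CC(=O)OC[C@@H]1[C@@H](C)[C@H](OC(=O)C[C@H](CC=O)C(C=O)C(C)O)C[C@H]1C1CO[Si](C(C)(C)C)(C(C)(C)C)OC1 | intermediate (not isolated)
19 | (1R,2R,3S,4R)-4-(2,2-di-tert-butyl-1,3,2-dioxasilinan-5-yl)-3-({[(3S,4E)-4-formyl-3-(2-oxoethyl)hex-4-enoyl]oxy}methyl)-2-methylcyclopentyl (3S,4E)-4-formyl-3-(2-oxoethyl)hex-4-enoate | C/C=C(/C=O)[C@@H](CC=O)CC(=O)OC[C@@H]1[C@@H](C)[C@H](OC(=O)C[C@H](CC=O)/C(C=O)=C\C)C[C@H]1C1CO[Si](C(C)(C)C)(C(C)(C)C)OC1 | intermediate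
20 | (1R,2R,3S,4R)-4-(1,3-dihydroxypropan-2-yl)-3-({[(3S,4E)-4-formyl-3-(2-oxoethyl)hex-4-enoyl]oxy}methyl)-2-methylcyclopentyl (3S,4E)-4-formyl-3-(2-oxoethyl)hex-4-enoate | C/C=C(/C=O)[C@@H](CC=O)CC(=O)OC[C@@H]1[C@@H](C)[C@H](OC(=O)C[C@H](CC=O)/C(C=O)=C\C)C[C@H]1C(CO)CO | target

**Totals**

Total step count: 12. Longest linear sequence: 12 steps (1 to 20); acid 12 and acetaldehyde 17 are bought, and step 11 consumes two molecules of 17.

**Steps most likely to fail**

Step 11 (new method). The amine may discriminate poorly between the two enantiotopic branches, because the two other groups on C3' (CH2CHO and CH2CO2R) are of similar size. Acetaldehyde may also self-condense, or a second condensation may occur within one arm. The fallback uses known chemistry only, sets out from diol 11 and returns at 19; it brings in each arm with its stereocentre already fixed from the chiral pool. Commercial (3aR,6aR)-2,2-dimethyl-3a,6a-dihydro-4H-cyclopenta[d][1,3]dioxol-4-one F1 would be hydrogenated (H2, Pd/C, EtOAc) to the saturated ketone F2. Its kinetic enolate on the CH2 side (LiN(i-Pr)2, THF, −78 °C) would be alkylated with methyl bromoacetate on the face opposite the acetonide to give the keto ester F3. Wittig ethylidenation (EtPPh3Br, KOt-Bu, THF) would give the ethylidene ester F4; the isomer with the methyl syn to the ring carbon that carries the acetate chain is wanted, and the other would be removed here. LiOH in THF/H2O would give the acid F5. Acid F5 would replace 12 under the conditions of steps 8 and 9: carbodiimide acylation of 11 to the primary monoester F6, then Mitsunobu inversion to the diester F7. Aqueous acetic acid at 40 °C would open both acetonides to the bis(cis-diol) F8. Glycol cleavage (NaIO4, THF/pH 7 buffer, 0 °C) would turn each diol into the enal and the CH2CHO group of one arm, which is 19, ready for step 12.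

Step 9. Substitution at the hindered secondary oxyphosphonium centre by a weakly acidic aliphatic acid may be slow, which would allow elimination towards a cyclopentene or acyl transfer with retention. The fallback sets out from diol 11 and returns at 14; it separates the inversion from the attachment of the arm. Mitsunobu reaction of 11 with 4-nitrobenzoic acid (PPh3, DIAD, toluene) would give the bis(4-nitrobenzoate) F9, inverted at the carbinol carbon. K2CO3 in MeOH would release the (1R,2R,3S,4R)-diol F10. Twofold carbodiimide esterification with 12 (2.4 equiv, EDC·HCl, DMAP, CH2Cl2) would give 14 without any selectivity demand.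

Step 5. Proton exchange between the magnesium enolate and the methylated ketone may give unmethylated and over-methylated ketones, or C-methylation may be sluggish. The fallback sets out from enone 6 and returns at 8; it places the methyl group before the conjugate addition. α-Iodination (I2, pyridine, CH2Cl2) would give (4S)-4-(2,2-di-tert-butyl-1,3,2-dioxasilinan-5-yl)-2-iodocyclopent-2-en-1-one F11 (descriptor changed by priority only). Stille coupling (Me4Sn, Pd2(dba)3, AsPh3, CuI, NMP) would give (4R)-4-(2,2-di-tert-butyl-1,3,2-dioxasilinan-5-yl)-2-methylcyclopent-2-en-1-one F12. Conjugate addition of (CH2=CH)2CuMgBr (THF, −78 °C; aq. NH4Cl), anti to the C4 group, then equilibration of C2 with K2CO3 in MeOH, should leave the methyl trans to the vinyl group, which is 8.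

**Further compounds**

F1 | step 11 | (3aR,6aR)-2,2-dimethyl-3a,6a-dihydro-4H-cyclopenta[d][1,3]dioxol-4-one (commercial) | O=C1C=C[C@H]2OC(C)(C)O[C@@H]12
F2 | step 11 | (3aR,6aR)-2,2-dimethyltetrahydro-4H-cyclopenta[d][1,3]dioxol-4-one | O=C1CC[C@H]2OC(C)(C)O[C@@H]12
F3 | step 11 | methyl 2-[(3aR,5S,6aR)-2,2-dimethyl-4-oxotetrahydro-4H-cyclopenta[d][1,3]dioxol-5-yl]acetate | O=C1[C@H](CC(=O)OC)C[C@H]2OC(C)(C)O[C@@H]12
F4 | step 11 | methyl 2-[(3aS,4E,5S,6aR)-4-ethylidene-2,2-dimethyltetrahydro-4H-cyclopenta[d][1,3]dioxol-5-yl]acetate | C/C=C1\[C@H](CC(=O)OC)C[C@H]2OC(C)(C)O[C@@H]12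
F5 | step 11 | 2-[(3aS,4E,5S,6aR)-4-ethylidene-2,2-dimethyltetrahydro-4H-cyclopenta[d][1,3]dioxol-5-yl]acetic acid | C/C=C1\[C@H](CC(=O)O)C[C@H]2OC(C)(C)O[C@@H]12
F6 | step 11 | primary monoester of diol 11 with acid F5 (secondary hydroxyl free, 1S) | C/C=C1\[C@H](CC(=O)OC[C@@H]3[C@@H](C)[C@@H](O)C[C@H]3C3CO[Si](C(C)(C)C)(C(C)(C)C)OC3)C[C@H]2OC(C)(C)O[C@@H]12
F7 | step 11 | diester of the silylene-protected core diol (1R) with two molecules of acid F5 | C/C=C1\[C@H](CC(=O)OC[C@@H]3[C@@H](C)[C@H](OC(=O)C[C@@H]4C[C@H]5OC(C)(C)O[C@H]5/C4=C/C)C[C@H]3C3CO[Si](C(C)(C)C)(C(C)(C)C)OC3)C[C@H]2OC(C)(C)O[C@@H]12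
F8 | step 11 | bis(cis-diol) from F7 after removal of both acetonides | C/C=C1\[C@H](CC(=O)OC[C@@H]3[C@@H](C)[C@H](OC(=O)C[C@@H]4C[C@@H](O)[C@@H](O)/C4=C/C)C[C@H]3C3CO[Si](C(C)(C)C)(C(C)(C)C)OC3)C[C@@H](O)[C@H]1O
F9 | step 9 | (1R,2R,3S,4R)-4-(2,2-di-tert-butyl-1,3,2-dioxasilinan-5-yl)-2-methyl-3-{[(4-nitrobenzoyl)oxy]methyl}cyclopentyl 4-nitrobenzoate | O=C(OC[C@@H]1[C@@H](C)[C@H](OC(=O)c2ccc(cc2)[N+](=O)[O-])C[C@H]1C1CO[Si](C(C)(C)C)(C(C)(C)C)OC1)c1ccc(cc1)[N+](=O)[O-]
F10 | step 9 | (1R,2R,3S,4R)-4-(2,2-di-tert-butyl-1,3,2-dioxasilinan-5-yl)-3-(hydroxymethyl)-2-methylcyclopentan-1-ol | OC[C@@H]1[C@@H](C)[C@H](O)C[C@H]1C1CO[Si](C(C)(C)C)(C(C)(C)C)OC1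
F11 | step 5 | (4S)-4-(2,2-di-tert-butyl-1,3,2-dioxasilinan-5-yl)-2-iodocyclopent-2-en-1-one | CC(C)(C)[Si]1(C(C)(C)C)OCC(CO1)[C@H]1C=C(I)C(=O)C1
F12 | step 5 | (4R)-4-(2,2-di-tert-butyl-1,3,2-dioxasilinan-5-yl)-2-methylcyclopent-2-en-1-one | CC(C)(C)[Si]1(C(C)(C)C)OCC(CO1)[C@H]1C=C(C)C(=O)C1
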